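**Remark (numbering and drawing convention):** cembrane numbering is used: C1 is the ring CH that carries C15 (C15=C17 methylene, C16 lactone carbonyl); C3 and C11 carry the acetates; C4–O–C7 is the tetrahydrofuran (C18 on C4); C8=C19; C12 is the lactone carbinol carbon (C20 on it). A centre that a later step erases is drawn without a descriptor.

## Retrosynthetic overview

1. Granosolide B is a 14-membered carbocycle bridged by a C4–O–C7 tetrahydrofuran and by an α-methylene-ε-lactone (ring atoms C15, C16, O, C12, C13, C14, C1); the last operations are C3 ketone reduction and acetylation.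
2. Key disconnection: C12–C13 and C1–C15 together. The enabling feature is that the C3 oxygen, taken as a ketone, makes C1 (β) and C13 (δ) the two electrophilic ends of a C3(=O)–C2=C1–C14=C13 dienone, while the lactone atoms C12–O–C16–C15 are a four-atom tether whose ends can both be made nucleophilic (C12 radical by decarboxylation, C15 phosphonate carbanion).
3. This formal (4+3) annulation closes the carbocycle and the ε-lactone from seco-acid 19, which contains only the tetrahydrofuran ring.
4. 19 comes from (R)-linalool (C2–C9, C18, C19 and the C4 stereocentre), tert-butyl 2-methylacetoacetate (C10–C12, C20; its ester carbon leaves as CO2), acrolein (C1, C14, C13), phosphonoacetic acid (C15, C16) and formaldehyde (C17).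
5. Ring order: tetrahydrofuran (step 1), then carbocycle and ε-lactone together (step 14).

Key step: step 14

## Route

Step 1
Reactants: 1 (R)-(−)-linalool
Product: 3 2-[(2S,5R)-5-ethenyl-5-methyloxolan-2-yl]propan-2-ol, via (3R,6R)-6,7-epoxylinalool 2 (not isolated)
Conditions: D-fructose-derived Shi ketone (30 mol %), KHSO5 (as 2KHSO5·KHSO4·K2SO4), K2CO3, Bu4NHSO4, MeCN/CH2(OMe)2/aq. buffer pH 10.5, 0 °C; then camphorsulfonic acid (cat.), CH2Cl2, 25 °C
Reagents that add atoms: potassium peroxymonosulfate, [K+].[O-]S(=O)(=O)OO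
Why: Shi epoxidation is reagent-controlled and should give the 6R epoxide of the trisubstituted alkene only (the vinyl group is too electron-poor), and acid-catalysed 5-exo-tet opening by the tertiary hydroxyl inverts that carbon to set C7 (S) cis to the vinyl group, while C4 comes from the chiral pool.

Step 2
Reactants: 3 2-[(2S,5R)-5-ethenyl-5-methyloxolan-2-yl]propan-2-ol
Product: 4 (2R,5S)-2-ethenyl-2-methyl-5-(prop-1-en-2-yl)oxolane
Conditions: Burgess reagent, benzene, 50 °C
Reagents that add atoms: none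
Why: Burgess dehydration is a syn elimination that should take one of the six accessible methyl hydrogens rather than the single ring hydrogen, giving the isopropenyl group without touching a stereocentre.

Step 3
Reactants: 4 (2R,5S)-2-ethenyl-2-methyl-5-(prop-1-en-2-yl)oxolane
Product: 5 (2R,5S)-5-(3-chloroprop-1-en-2-yl)-2-ethenyl-2-methyloxolane
Conditions: Ca(OCl)2, CO2 (solid), CH2Cl2/H2O, 0 °C
Reagents that add atoms: calcium hypochlorite, [Ca+2].[O-]Cl.[O-]Cl
Why: ene-type allylic chlorination with HOCl attacks only the electron-rich 1,1-disubstituted alkene (the vinyl group has no allylic hydrogen), and proton loss from the methyl group gives the 2-(chloromethyl)allyl unit.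

Step 4
Reactants: 5 (2R,5S)-5-(3-chloroprop-1-en-2-yl)-2-ethenyl-2-methyloxolane; 6 tert-butyl 2-methyl-3-oxobutanoate
Product: 7 tert-butyl 6-[(2S,5R)-5-ethenyl-5-methyloxolan-2-yl]-2-methyl-3-oxohept-6-enoate (C2 epimers)
Conditions: 6, NaH, THF, 0 °C; n-BuLi, 0 °C; then 5, 0 → 25 °C; cold aq. HCl
Reagents that add atoms: none
Why: Weiler dianion alkylation occurs at the terminal γ-carbon of the β-keto ester and forms C9–C10 (SN2 and SN2′ attack on the symmetrical 2-substituted allyl chloride give the same product).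

Step 5
Reactants: 7 tert-butyl 6-[(2S,5R)-5-ethenyl-5-methyloxolan-2-yl]-2-methyl-3-oxohept-6-enoate
Product: 8 tert-butyl (3R)-6-[(2S,5R)-5-ethenyl-5-methyloxolan-2-yl]-3-hydroxy-2-methylhept-6-enoate (C2 epimers)
Conditions: RuCl2[(R)-BINAP] (1 mol %), H2 (4 atm), MeOH, 50 °C
Reagents that add atoms: none
Why: Noyori hydrogenation of the β-keto ester is catalyst-controlled through ester chelation ((R)-BINAP should give the 3R carbinol, which is C11) and leaves isolated alkenes alone; the α-centre is not controlled because the next step planarises it.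

Step 6
Reactants: 8 tert-butyl (3R)-6-[(2S,5R)-5-ethenyl-5-methyloxolan-2-yl]-3-hydroxy-2-methylhept-6-enoate
Product: 9 tert-butyl (2R,3R)-6-[(2S,5R)-5-ethenyl-5-methyloxolan-2-yl]-2,3-dihydroxy-2-methylhept-6-enoate
Conditions: LiN(i-Pr)2 (2.3 equiv), THF, −78 → −20 °C; 2-(phenylsulfonyl)-3-phenyloxaziridine, −78 °C; aq. NH4Cl
Reagents that add atoms: 2-(phenylsulfonyl)-3-phenyloxaziridine, O=S(=O)(N1OC1c1ccccc1)c1ccccc1
Why: Frater–Seebach-type hydroxylation of the lithium-chelated dianion with a Davis oxaziridine puts oxygen on C12 anti to the C10 chain; the C12 configuration obtained does not matter because C12 becomes a radical in step 14.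

Step 7
Reactants: 9 tert-butyl (2R,3R)-6-[(2S,5R)-5-ethenyl-5-methyloxolan-2-yl]-2,3-dihydroxy-2-methylhept-6-enoate
Product: 10 tert-butyl (4R,5R)-5-{3-[(2S,5R)-5-ethenyl-5-methyloxolan-2-yl]but-3-en-1-yl}-2,2,4-trimethyl-1,3-dioxolane-4-carboxylate
Conditions: Me2C(OMe)2, pyridinium p-toluenesulfonate (cat.), CH2Cl2, 25 °C
Reagents that add atoms: 2,2-dimethoxypropane, COC(C)(C)OC
Why: acid-catalysed acetonide formation protects the 1,2-diol, which would otherwise undergo oxypalladation in step 8 and consume base in step 9.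

Step 8
Reactants: 10 tert-butyl (4R,5R)-5-{3-[(2S,5R)-5-ethenyl-5-methyloxolan-2-yl]but-3-en-1-yl}-2,2,4-trimethyl-1,3-dioxolane-4-carboxylate
Product: 11 tert-butyl (4R,5R)-5-{3-[(2S,5R)-5-acetyl-5-methyloxolan-2-yl]but-3-en-1-yl}-2,2,4-trimethyl-1,3-dioxolane-4-carboxylate
Conditions: PdCl2 (10 mol %), CuCl, O2 (1 atm), DMF/H2O 7:1, 25 °C
Reagents that add atoms: water, O (source of the carbonyl oxygen; O2 is the terminal oxidant)
Why: Tsuji–Wacker oxidation converts the monosubstituted vinyl group into the methyl ketone (Markovnikov), placing the C3 oxygen, while the 1,1-disubstituted alkene reacts far more slowly.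

Step 9
Reactants: 11 tert-butyl (4R,5R)-5-{3-[(2S,5R)-5-acetyl-5-methyloxolan-2-yl]but-3-en-1-yl}-2,2,4-trimethyl-1,3-dioxolane-4-carboxylate; 12 acrolein
Product: 14 tert-butyl (4R,5R)-2,2,4-trimethyl-5-(3-{(2S,5R)-5-methyl-5-[(2E)-penta-2,4-dienoyl]oxolan-2-yl}but-3-en-1-yl)-1,3-dioxolane-4-carboxylate, via β-acetoxy ketone 13 (not isolated)
Conditions: LiN(i-Pr)2, THF, −78 °C; 12; Ac2O, −78 → 0 °C; DBU, 25 °C
Reagents that add atoms: acetic anhydride, CC(=O)OC(C)=O (acetyl group of intermediate 13 only)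
Why: aldol addition of the only possible lithium enolate to acrolein, acetylation of the aldolate and E1cB elimination with DBU should give the (E)-dienone, adding C1, C14 and C13.

Step 10
Reactants: 14 tert-butyl (4R,5R)-2,2,4-trimethyl-5-(3-{(2S,5R)-5-methyl-5-[(2E)-penta-2,4-dienoyl]oxolan-2-yl}but-3-en-1-yl)-1,3-dioxolane-4-carboxylate
Product: 15 tert-butyl (2R,3R)-2,3-dihydroxy-2-methyl-6-{(2S,5R)-5-methyl-5-[(2E)-penta-2,4-dienoyl]oxolan-2-yl}hept-6-enoate
Conditions: p-TsOH (cat.), MeOH, 25 °C
Reagents that add atoms: none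
Why: acid-catalysed transketalisation removes the acetonide under conditions that the tert-butyl ester and the dienone should tolerate.

Step 11
Reactants: 15 tert-butyl (2R,3R)-2,3-dihydroxy-2-methyl-6-{(2S,5R)-5-methyl-5-[(2E)-penta-2,4-dienoyl]oxolan-2-yl}hept-6-enoate
Product: 16 tert-butyl (2R,3R)-3-acetoxy-2-hydroxy-2-methyl-6-{(2S,5R)-5-methyl-5-[(2E)-penta-2,4-dienoyl]oxolan-2-yl}hept-6-enoate
Conditions: Ac2O (1.3 equiv), pyridine, DMAP (cat.), CH2Cl2, 0 °C
Reagents that add atoms: acetic anhydride, CC(=O)OC(C)=O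
Why: DMAP-catalysed acylation is selective for the secondary C11 hydroxyl over the hindered tertiary C12 hydroxyl and installs the C11 acetate of the target.

Step 12
Reactants: 16 tert-butyl (2R,3R)-3-acetoxy-2-hydroxy-2-methyl-6-{(2S,5R)-5-methyl-5-[(2E)-penta-2,4-dienoyl]oxolan-2-yl}hept-6-enoate; 17 2-(diethoxyphosphoryl)acetic acid
Product: 18 tert-butyl (2R,3R)-3-acetoxy-2-{[2-(diethoxyphosphoryl)acetyl]oxy}-2-methyl-6-{(2S,5R)-5-methyl-5-[(2E)-penta-2,4-dienoyl]oxolan-2-yl}hept-6-enoate
Conditions: 17, DCC, DMAP (cat.), CH2Cl2, 0 → 25 °C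
Reagents that add atoms: none
Why: Steglich esterification of phosphonoacetic acid proceeds through a ketene-like acylating species that should acylate even the hindered tertiary alcohol, attaching C15–C16.

Step 13
Reactants: 18 tert-butyl (2R,3R)-3-acetoxy-2-{[2-(diethoxyphosphoryl)acetyl]oxy}-2-methyl-6-{(2S,5R)-5-methyl-5-[(2E)-penta-2,4-dienoyl]oxolan-2-yl}hept-6-enoate
Product: 19 (2R,3R)-3-acetoxy-2-{[2-(diethoxyphosphoryl)acetyl]oxy}-2-methyl-6-{(2S,5R)-5-methyl-5-[(2E)-penta-2,4-dienoyl]oxolan-2-yl}hept-6-enoic acid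
Conditions: Me3SiOTf, 2,6-lutidine, CH2Cl2, 0 °C; aq. KH2PO4
Reagents that add atoms: none
Why: silyl triflate-mediated tert-butyl ester cleavage (loss of isobutene) frees the acid without base, so dienone, phosphonoacetate and acetate should survive.

Step 14
Reactants: 19 (2R,3R)-3-acetoxy-2-{[2-(diethoxyphosphoryl)acetyl]oxy}-2-methyl-6-{(2S,5R)-5-methyl-5-[(2E)-penta-2,4-dienoyl]oxolan-2-yl}hept-6-enoic acid
Product: 22 3-deacetoxy-3-oxogranosolide B (α-methylene-ε-lactone with C3 ketone and C11 acetate), via macrocyclic enone 20 (not isolated), via phosphono lactone 21 (not isolated)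
Conditions: [Ir(dF(CF3)ppy)2(dtbbpy)]PF6 (2 mol %), K2HPO4, DMF (1 mM), blue LEDs, 25 °C; then LiCl, DBU, 25 °C; then (CH2O)n, 40 °C
Reagents that add atoms: formaldehyde (from paraformaldehyde), C=O
Why: Proposed new method: the excited iridium photocatalyst oxidises the carboxylate of 19, loss of CO2 gives the tertiary α-acyloxy C12 radical, and this closes the 14-membered ring (14-endo-trig) by 1,6-addition to the terminal δ-carbon C13 of the dienone; reduction and protonation of the dienolate radical and DBU equilibration give enone 20, the LiCl/DBU-generated phosphonate carbanion C15 then adds to the β-carbon C1 (7-exo-trig Michael) to give 21, and Horner–Wadsworth–Emmons olefination with formaldehyde installs C17, so that C12–O–C16–C15 acts as a 1,4-bis-nucleophile and the dienone as a 1,3-bis-electrophile in a formal (4+3) annulation. The closest known reaction types are the photoredox decarboxylative Giese macrocyclisation, the 1,6-addition of tertiary radicals to electron-poor dienes, and the intramolecular Michael addition/HWE methylenation of phosphonoacetates; they have not been merged in one pot or used to close an ε-lactone. C12 is set in the macrocyclisation by 1,2-induction from C11 (Felkin-type transition state with the C10 chain anti to the incoming C13, the two C–O bonds gauche and C20 next to H-11), which should favour 12R but is not secured. C1 is set in the reversible Michael closure, where the lactone with C2 and C11 trans on the seven-membered ring should accumulate before the irreversible olefination. The step needs δ- rather than β-attack of the radical (the terminal CH2 is least hindered and gives the most delocalised radical), macrocyclisation rather than 6-endo capture by the C8=C19 alkene (polarity matching of the nucleophilic radical with the dienone, high dilution), and a carbanion that stays silent in the radical stage (K2HPO4 deprotonates the acid but not the phosphonoacetate).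

Step 15
Reactants: 22 3-deacetoxy-3-oxogranosolide B
Product: 23 3-O-deacetylgranosolide B ((3S)-alcohol)
Conditions: Zn(BH4)2, Et2O, −40 → 0 °C; aq. NH4Cl
Reagents that add atoms: none
Why: chelation-controlled reduction (Cram chelate between the tetrahydrofuran oxygen and the ketone) should deliver hydride from the face of the C18 methyl group to give the 3S alcohol, and Zn(BH4)2 should leave lactone, acetate and the α-methylene unit alone at low temperature.

Step 16
Reactants: 23 3-O-deacetylgranosolide B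
Product: 24 granosolide B
Conditions: Ac2O, pyridine, DMAP (cat.), CH2Cl2, 25 °C
Reagents that add atoms: acetic anhydride, CC(=O)OC(C)=O
Why: DMAP-catalysed acetylation of the secondary C3 hydroxyl completes the target without touching any stereocentre.

## Compound list

1 | (R)-(−)-linalool | C=C[C@](C)(O)CCC=C(C)C | starting material
2 | (3R,6R)-6,7-epoxylinalool | C=C[C@](C)(O)CC[C@H]1OC1(C)C | intermediate (not isolated)
3 | 2-[(2S,5R)-5-ethenyl-5-methyloxolan-2-yl]propan-2-ol | C=C[C@@]1(C)CC[C@H](O1)C(C)(C)O | intermediate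
4 | (2R,5S)-2-ethenyl-2-methyl-5-(prop-1-en-2-yl)oxolane | C=C[C@@]1(C)CC[C@H](O1)C(C)=C | intermediate
5 | (2R,5S)-5-(3-chloroprop-1-en-2-yl)-2-ethenyl-2-methyloxolane | C=C[C@@]1(C)CC[C@H](O1)C(=C)CCl | intermediate
6 | tert-butyl 2-methyl-3-oxobutanoate | CC(=O)C(C)C(=O)OC(C)(C)C | starting material
7 | tert-butyl 6-[(2S,5R)-5-ethenyl-5-methyloxolan-2-yl]-2-methyl-3-oxohept-6-enoate (C2 epimers) | C=C[C@@]1(C)CC[C@H](O1)C(=C)CCC(=O)C(C)C(=O)OC(C)(C)C | intermediate
8 | tert-butyl (3R)-6-[(2S,5R)-5-ethenyl-5-methyloxolan-2-yl]-3-hydroxy-2-methylhept-6-enoate (C2 epimers) | C=C[C@@]1(C)CC[C@H](O1)C(=C)CC[C@@H](O)C(C)C(=O)OC(C)(C)C | intermediate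
9 | tert-butyl (2R,3R)-6-[(2S,5R)-5-ethenyl-5-methyloxolan-2-yl]-2,3-dihydroxy-2-methylhept-6-enoate | C=C[C@@]1(C)CC[C@H](O1)C(=C)CC[C@@H](O)[C@@](C)(O)C(=O)OC(C)(C)C | intermediate
10 | tert-butyl (4R,5R)-5-{3-[(2S,5R)-5-ethenyl-5-methyloxolan-2-yl]but-3-en-1-yl}-2,2,4-trimethyl-1,3-dioxolane-4-carboxylate | C=C[C@@]1(C)CC[C@H](O1)C(=C)CC[C@H]2OC(C)(C)O[C@@]2(C)C(=O)OC(C)(C)C | intermediate
11 | tert-butyl (4R,5R)-5-{3-[(2S,5R)-5-acetyl-5-methyloxolan-2-yl]but-3-en-1-yl}-2,2,4-trimethyl-1,3-dioxolane-4-carboxylate | CC(=O)[C@@]1(C)CC[C@H](O1)C(=C)CC[C@H]2OC(C)(C)O[C@@]2(C)C(=O)OC(C)(C)C | intermediate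
12 | acrolein | C=CC=O | starting material
13 | β-acetoxy ketone (aldol acetate of 11, C1 epimers) | CC(=O)OC(C=C)CC(=O)[C@@]1(C)CC[C@H](O1)C(=C)CC[C@H]2OC(C)(C)O[C@@]2(C)C(=O)OC(C)(C)C | intermediate (not isolated)
14 | tert-butyl (4R,5R)-2,2,4-trimethyl-5-(3-{(2S,5R)-5-methyl-5-[(2E)-penta-2,4-dienoyl]oxolan-2-yl}but-3-en-1-yl)-1,3-dioxolane-4-carboxylate | C=C/C=C/C(=O)[C@@]1(C)CC[C@H](O1)C(=C)CC[C@H]2OC(C)(C)O[C@@]2(C)C(=O)OC(C)(C)C | intermediate
15 | tert-butyl (2R,3R)-2,3-dihydroxy-2-methyl-6-{(2S,5R)-5-methyl-5-[(2E)-penta-2,4-dienoyl]oxolan-2-yl}hept-6-enoate | C=C/C=C/C(=O)[C@@]1(C)CC[C@H](O1)C(=C)CC[C@@H](O)[C@@](C)(O)C(=O)OC(C)(C)C | intermediate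
16 | tert-butyl (2R,3R)-3-acetoxy-2-hydroxy-2-methyl-6-{(2S,5R)-5-methyl-5-[(2E)-penta-2,4-dienoyl]oxolan-2-yl}hept-6-enoate | C=C/C=C/C(=O)[C@@]1(C)CC[C@H](O1)C(=C)CC[C@@H](OC(C)=O)[C@@](C)(O)C(=O)OC(C)(C)C | intermediate
17 | 2-(diethoxyphosphoryl)acetic acid | CCOP(=O)(CC(=O)O)OCC | starting material
18 | tert-butyl (2R,3R)-3-acetoxy-2-{[2-(diethoxyphosphoryl)acetyl]oxy}-2-methyl-6-{(2S,5R)-5-methyl-5-[(2E)-penta-2,4-dienoyl]oxolan-2-yl}hept-6-enoate | C=C/C=C/C(=O)[C@@]1(C)CC[C@H](O1)C(=C)CC[C@@H](OC(C)=O)[C@@](C)(OC(=O)CP(=O)(OCC)OCC)C(=O)OC(C)(C)C | intermediate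
19 | (2R,3R)-3-acetoxy-2-{[2-(diethoxyphosphoryl)acetyl]oxy}-2-methyl-6-{(2S,5R)-5-methyl-5-[(2E)-penta-2,4-dienoyl]oxolan-2-yl}hept-6-enoic acid | C=C/C=C/C(=O)[C@@]1(C)CC[C@H](O1)C(=C)CC[C@@H](OC(C)=O)[C@@](C)(OC(=O)CP(=O)(OCC)OCC)C(O)=O | intermediate
20 | macrocyclic (1E)-enone: 14-membered carbocycle with C3 ketone, C4–O–C7 tetrahydrofuran, C8=C19, 11-acetoxy and 12-[(diethoxyphosphoryl)acetoxy] groups | CCOP(=O)(OCC)CC(=O)O[C@]2(C)CC/C=C/C(=O)[C@@]1(C)CC[C@H](O1)C(=C)CC[C@H]2OC(C)=O | intermediate (not isolated)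
21 | phosphono lactone: ε-lactone closed, C15 bearing P(O)(OEt)2 (C15 epimers), C3 ketone | CCOP(=O)(OCC)C1C(=O)O[C@]2(C)CC[C@@H]1CC(=O)[C@@]1(C)CC[C@H](O1)C(=C)CC[C@H]2OC(C)=O | intermediate (not isolated)
22 | 3-deacetoxy-3-oxogranosolide B | C=C1C(=O)O[C@]2(C)CC[C@@H]1CC(=O)[C@@]1(C)CC[C@H](O1)C(=C)CC[C@H]2OC(C)=O | intermediate
23 | 3-O-deacetylgranosolide B ((3S)-alcohol) | C=C1C(=O)O[C@]2(C)CC[C@@H]1C[C@H](O)[C@@]1(C)CC[C@H](O1)C(=C)CC[C@H]2OC(C)=O | intermediate
24 | granosolide B | C=C1C(=O)O[C@]2(C)CC[C@@H]1C[C@H](OC(C)=O)[C@@]1(C)CC[C@H](O1)C(=C)CC[C@H]2OC(C)=O | target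

## Step count and risks

Total step count: 16. Longest linear sequence: 16 steps, from (R)-linalool 1.

The three steps most likely to fail:

**Step 14.** The acyclic C12 radical may add with poor facial selectivity, may be captured by the C8=C19 alkene (6-endo), or the carbanion may close the lactone to the wrong C1 epimer. The fallback uses established reactions only, run stepwise with a ring-constrained radical; it sets out from 15 and comes back at 20. Cleavage of the tert-butyl ester of 15 (Me3SiOTf, 2,6-lutidine) gives the dihydroxy acid F1. 2-Methoxypropene with pyridinium p-toluenesulfonate, then a brief aqueous wash, gives the acetonide acid F2. Photoredox decarboxylative Giese macrocyclisation ([Ir(dF(CF3)ppy)2(dtbbpy)]PF6, K2HPO4, DMF, blue LEDs; then DBU) now runs through a 1,3-dioxolan-4-yl ring radical, which should take up C13 trans to the C10 chain (the 12R configuration), and gives the macrocyclic enone acetonide F3. p-TsOH in MeOH frees the macrocyclic enone diol F4, which is kept cold and acylated at once because its tertiary hydroxyl can add to the enone. Ac2O/pyridine gives the macrocyclic enone 11-acetate F5, and DCC-mediated esterification with 17 gives 20. Compound 20 is isolated and taken through the LiCl/DBU and paraformaldehyde stages of step 14 to 22.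

**Step 15.** Hydride may be delivered to the wrong face of the C3 ketone (Felkin-type or macrocycle-controlled attack instead of chelation control). The fallback sets out from 22 and comes back at 24: the epimeric (3R)-alcohol F6 obtained in that case is not discarded but esterified under Mitsunobu conditions (PPh3, diisopropyl azodicarboxylate, acetic acid, toluene), which inverts C3 and installs the acetate in one operation.

**Step 9.** Acrolein may polymerise under the enolate conditions, or the dienone may be lost during the DBU elimination. The fallback sets out from 11 and comes back at 14: condensation of 11 with N,N-dimethylformamide dimethyl acetal (neat, 110 °C) gives the (E)-enaminone F7, and vinylmagnesium bromide (THF, −78 → 0 °C, acidic work-up) adds 1,4 and expels dimethylamine to give 14.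

## Further compounds

F1 | step 14 | (2R,3R)-2,3-dihydroxy-2-methyl-6-{(2S,5R)-5-methyl-5-[(2E)-penta-2,4-dienoyl]oxolan-2-yl}hept-6-enoic acid | C=C/C=C/C(=O)[C@@]1(C)CC[C@H](O1)C(=C)CC[C@@H](O)[C@@](C)(O)C(O)=O
F2 | step 14 | (4R,5R)-2,2,4-trimethyl-5-(3-{(2S,5R)-5-methyl-5-[(2E)-penta-2,4-dienoyl]oxolan-2-yl}but-3-en-1-yl)-1,3-dioxolane-4-carboxylic acid | C=C/C=C/C(=O)[C@@]1(C)CC[C@H](O1)C(=C)CC[C@H]2OC(C)(C)O[C@@]2(C)C(O)=O
F3 | step 14 | macrocyclic (1E)-enone 11,12-acetonide (C3 ketone, C4–O–C7 tetrahydrofuran, C8=C19) | CC1(C)O[C@]2(C)CC/C=C/C(=O)[C@@]3(C)CC[C@H](O3)C(=C)CC[C@H]2O1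
F4 | step 14 | macrocyclic (1E)-enone 11,12-diol | O[C@]2(C)CC/C=C/C(=O)[C@@]3(C)CC[C@H](O3)C(=C)CC[C@H]2O
F5 | step 14 | macrocyclic (1E)-enone 11-acetate with free 12-hydroxyl | O[C@]2(C)CC/C=C/C(=O)[C@@]3(C)CC[C@H](O3)C(=C)CC[C@H]2OC(C)=O
F6 | step 15 | 3-epi-3-O-deacetylgranosolide B ((3R)-alcohol) | C=C1C(=O)O[C@]2(C)CC[C@@H]1C[C@@H](O)[C@@]1(C)CC[C@H](O1)C(=C)CC[C@H]2OC(C)=O
F7 | step 9 | tert-butyl (4R,5R)-5-(3-{(2S,5R)-5-[(2E)-3-(dimethylamino)prop-2-enoyl]-5-methyloxolan-2-yl}but-3-en-1-yl)-2,2,4-trimethyl-1,3-dioxolane-4-carboxylate | CN(C)/C=C/C(=O)[C@@]1(C)CC[C@H](O1)C(=C)CC[C@H]2OC(C)(C)O[C@@]2(C)C(=O)OC(C)(C)C
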